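**Retrosynthetic overview**

- Numbering: lactone carbonyl C1, acyloxy carbon C2, alkene C5=C6, carbinols C7 and C8, propyl-bearing C9; the ten-membered ring is O–C1…C9. The route rests on the erythro pair made by the ring oxygen on C9 and the free hydroxyl on C8, next to the C7 carbinol. This is the pattern left when a trans-8,9-epoxy-7-ol is opened at C9 by the C1 carboxylate.
- Disconnections: (a) the tert-butyl ester on the muconate, removed last; (b) the lactone O–C9 bond, back to seco epoxy acid 15, closed by titanium-mediated opening of the epoxide by the tethered carboxylate with inversion at C9; (c) the C6–C7 bond, back to epoxy aldehyde 3 and the alkenylzinc made from alkyne 11.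
- Aldehyde 3 comes from (E)-hex-2-en-1-ol by asymmetric epoxidation and oxidation. Alkyne 11 comes from L-homopropargylglycine (diazotization with retention sets C2), a silyl ester at C1 and mono-tert-butyl muconate on the C2 oxygen.
- Ring order: the oxirane is made first (step 1). The ten-membered lactone, the only ring of the target, forms in step 9 as the oxirane is consumed.

Key step: step 9

Remark: the C1–C6 hydroxy acid is taken from commercial L-homopropargylglycine, and its diazotization is assumed to go with the usual net retention; this replaces a longer chiral-pool sequence.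

**Route**

Step 1
Reactants: 1 (E)-hex-2-en-1-ol
Product: 2 [(2S,3S)-3-propyloxiran-2-yl]methanol
Conditions: Ti(OiPr)4 (5 mol %), L-(+)-diethyl tartrate (6 mol %), anhydrous t-BuOOH in isooctane, 4 Å MS, CH2Cl2, −20 °C
Reagents that add atoms: tert-butyl hydroperoxide, CC(C)(C)OO
Why: Sharpless asymmetric epoxidation; the titanium tartrate complex binds the allylic alcohol and the peroxide, and with the L-(+)-tartrate oxygen should be delivered to the alkene face that gives the (2S,3S)-trans-epoxide, which fixes C8 and the pre-inversion configuration of C9.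

Step 2
Reactants: 2 [(2S,3S)-3-propyloxiran-2-yl]methanol
Product: 3 (2R,3S)-3-propyloxirane-2-carbaldehyde
Conditions: TEMPO (10 mol %), PhI(OAc)2, CH2Cl2, rt; aq Na2S2O3/NaHCO3 wash, bulb-to-bulb distillation
Reagents that add atoms: none
Why: TEMPO (oxoammonium) oxidation of the primary alcohol stops at the aldehyde under near-neutral conditions, so the epoxide and both stereocentres should be untouched (the C2 descriptor changes only through CIP priorities).

Step 3
Reactants: 4 L-homopropargylglycine [(2S)-2-aminohex-5-ynoic acid]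
Product: 7 (2S)-2-hydroxyhex-5-ynoic acid, via diazonium carboxylate 5 (not isolated), via alpha-lactone 6 (not isolated)
Conditions: NaNO2, 1 M aq H2SO4, 0 °C → rt
Reagents that add atoms: water, O
Why: Diazotization of the α-amino acid; the neighbouring carboxylate displaces N2 with inversion to the α-lactone, which water opens with a second inversion, so the S configuration that becomes C2 is retained, and the terminal alkyne is inert to nitrous acid.

Step 4
Reactants: 7 (2S)-2-hydroxyhex-5-ynoic acid
Product: 8 triisopropylsilyl (2S)-2-hydroxyhex-5-ynoate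
Conditions: i-Pr3SiCl (1.05 equiv), Et3N (1.1 equiv), CH2Cl2, 0 °C
Reagents that add atoms: triisopropylsilyl chloride, CC(C)[Si](Cl)(C(C)C)C(C)C
Why: Silyl ester formation; the triethylammonium carboxylate should be silylated much faster than the secondary hydroxyl by the bulky chlorosilane, giving a C1 ester that tolerates organoboron and organozinc reagents and is later removed by fluoride without acid or base.

Step 5
Reactants: 9 (2E,4E)-hexa-2,4-dienedioic acid (muconic acid)
Product: 10 (2E,4E)-6-tert-butoxy-6-oxohexa-2,4-dienoic acid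
Conditions: tert-butyl 2,2,2-trichloroacetimidate (1.0 equiv), THF–DMF, rt; NaHCO3 extraction, acidification, extraction into CH2Cl2
Reagents that add atoms: tert-butyl 2,2,2-trichloroacetimidate, CC(C)(C)OC(=N)C(Cl)(Cl)Cl
Why: O-tert-butylation of a carboxylic acid by the imidate, which the acid itself protonates; with one equivalent the half ester forms statistically and should be separable from the neutral diester and the insoluble diacid by acid–base extraction.

Step 6
Reactants: 8 triisopropylsilyl (2S)-2-hydroxyhex-5-ynoate; 10 (2E,4E)-6-tert-butoxy-6-oxohexa-2,4-dienoic acid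
Product: 11 triisopropylsilyl (2S)-2-{[(2E,4E)-6-tert-butoxy-6-oxohexa-2,4-dienoyl]oxy}hex-5-ynoate
Conditions: DCC, DMAP (10 mol %), CH2Cl2, 0 °C → rt
Reagents that add atoms: none
Why: Steglich esterification (carbodiimide activation, DMAP acyl transfer) acylates the C2 hydroxyl without touching the stereocentre, the silyl ester or the alkyne.

Step 7
Reactants: 11 triisopropylsilyl (2S)-2-{[(2E,4E)-6-tert-butoxy-6-oxohexa-2,4-dienoyl]oxy}hex-5-ynoate; 3 (2R,3S)-3-propyloxirane-2-carbaldehyde
Product: 14 triisopropylsilyl (2S,5E,7R)-2-{[(2E,4E)-6-tert-butoxy-6-oxohexa-2,4-dienoyl]oxy}-7-hydroxy-7-[(2S,3S)-3-propyloxiran-2-yl]hept-5-enoate, via alkenylborane 12 (not isolated), via alkenyl(methyl)zinc 13 (not isolated)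
Conditions: Cy2BH (from BH3·SMe2 and cyclohexene), toluene, 0 °C → rt; Me2Zn, −78 °C; (+)-MIB [(2R)-3-exo-morpholinoisoborneol, 5 mol %], then 3, −78 → −10 °C; aq NH4Cl
Reagents that add atoms: none
Why: Syn-hydroboration of the terminal alkyne gives the E-alkenylborane, boron-to-zinc exchange gives the alkenylzinc, and the amino alcohol–zinc catalyst adds it to the aldehyde with retention of alkene geometry (catalytic asymmetric alkenylzinc addition); the (+)-ligand antipode is chosen to direct attack to the Re face, which should give 7R (threo to the epoxide) against the modest Felkin–Anh preference of the epoxy aldehyde, while esters, dienoate and epoxide are expected to be inert to the organozinc at this temperature.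

Step 8
Reactants: 14 triisopropylsilyl (2S,5E,7R)-2-{[(2E,4E)-6-tert-butoxy-6-oxohexa-2,4-dienoyl]oxy}-7-hydroxy-7-[(2S,3S)-3-propyloxiran-2-yl]hept-5-enoate
Product: 15 (2S,5E,7R)-2-{[(2E,4E)-6-tert-butoxy-6-oxohexa-2,4-dienoyl]oxy}-7-hydroxy-7-[(2S,3S)-3-propyloxiran-2-yl]hept-5-enoic acid
Conditions: Bu4NF/AcOH (1:1, 1.1 equiv), THF, 0 °C; pH 4 buffer work-up; used at once as a dilute solution
Reagents that add atoms: none
Why: Fluoride attacks silicon of the silyl ester (desilylation) much faster than anything happens at the epoxide, dienoate or tert-butyl ester, and the acetic acid buffer should prevent alkoxide-driven epoxide migration (Payne rearrangement) from C7.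

Step 9
Reactants: 15 (2S,5E,7R)-2-{[(2E,4E)-6-tert-butoxy-6-oxohexa-2,4-dienoyl]oxy}-7-hydroxy-7-[(2S,3S)-3-propyloxiran-2-yl]hept-5-enoic acid
Product: 17 tert-butyl (2E,4E)-6-{[(3S,6E,8R,9S,10R)-8,9-dihydroxy-2-oxo-10-propyl-3,4,5,8,9,10-hexahydro-2H-oxecin-3-yl]oxy}-6-oxohexa-2,4-dienoate, via titanium chelate 16 (not isolated)
Conditions: Ti(OiPr)4 (1.5 equiv), CH2Cl2, syringe-pump addition of 15 to about 1 mM final concentration, 25 → 35 °C; then 10 % aq tartaric acid
Reagents that add atoms: none
Why: Proposed new method: Ti(OiPr)4 should exchange isopropoxide for the C7 alkoxide and the C1 carboxylate of 15, the epoxide oxygen coordinates titanium within the 2,3-epoxy alkoxide chelate, and the carboxylate attacks C9 anti to the polarised C9–O bond in an SN2 opening driven by release of ring strain, after which aqueous acid frees the C8 hydroxyl. The closest known reaction is the Ti(OiPr)4-mediated, C3-selective opening of 2,3-epoxy alcohols by external carboxylic acids; tethering the acid to close a medium-ring lactone is the untested extension. The ten-membered ring (O, C1–C9) closes by O–C9 bond formation in the endo mode at the epoxide carbon distal to the tether, the exo alternative at C8 leading to a nine-membered lactone. C9 is the only new stereocentre and is set as 9R by backside attack on the (9S)-epoxide carbon, while C7 and C8 are carried unchanged, so the trans-epoxide should give the erythro C8/C9 pair. The step needs C9-over-C8 regioselectivity, which the titanium chelate at the C7 oxygen and the inductive deactivation of C8 by that oxygen should secure, and intra- over intermolecular opening, which slow addition to high dilution should secure; opening by isopropanol and titanium-catalysed transesterification are expected to be slow at these temperatures.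

Step 10
Reactants: 17 tert-butyl (2E,4E)-6-{[(3S,6E,8R,9S,10R)-8,9-dihydroxy-2-oxo-10-propyl-3,4,5,8,9,10-hexahydro-2H-oxecin-3-yl]oxy}-6-oxohexa-2,4-dienoate
Product: 18 (2E,4E)-6-{[(3S,6E,8R,9S,10R)-8,9-dihydroxy-2-oxo-10-propyl-3,4,5,8,9,10-hexahydro-2H-oxecin-3-yl]oxy}-6-oxohexa-2,4-dienoic acid
Conditions: CF3CO2H/CH2Cl2 (1:4), 0 °C → rt; co-evaporation with toluene
Reagents that add atoms: none
Why: Acidolysis of the tert-butyl ester (loss of the tert-butyl cation as isobutene) should free the muconic half acid, while the lactone, the C2 ester and the diol are expected to survive brief cold exposure.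

**Compound list**

1 | (E)-hex-2-en-1-ol | CCC/C=C/CO | starting material
2 | [(2S,3S)-3-propyloxiran-2-yl]methanol | CCC[C@@H]1O[C@H]1CO | intermediate
3 | (2R,3S)-3-propyloxirane-2-carbaldehyde | CCC[C@@H]1O[C@H]1C=O | intermediate
4 | L-homopropargylglycine, (2S)-2-aminohex-5-ynoic acid | N[C@@H](CCC#C)C(=O)O | starting material
5 | (2S)-2-diazoniohex-5-ynoate (diazonium carboxylate) | N#[N+][C@@H](CCC#C)C([O-])=O | intermediate
6 | (3R)-3-(but-3-yn-1-yl)oxiran-2-one (alpha-lactone) | C#CCC[C@H]1OC1=O | intermediate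
7 | (2S)-2-hydroxyhex-5-ynoic acid | O[C@@H](CCC#C)C(=O)O | intermediate
8 | triisopropylsilyl (2S)-2-hydroxyhex-5-ynoate | CC(C)[Si](C(C)C)(C(C)C)OC(=O)[C@@H](O)CCC#C | intermediate
9 | (2E,4E)-hexa-2,4-dienedioic acid (muconic acid) | OC(=O)/C=C/C=C/C(=O)O | starting material
10 | (2E,4E)-6-tert-butoxy-6-oxohexa-2,4-dienoic acid | OC(=O)/C=C/C=C/C(=O)OC(C)(C)C | intermediate
11 | triisopropylsilyl (2S)-2-{[(2E,4E)-6-tert-butoxy-6-oxohexa-2,4-dienoyl]oxy}hex-5-ynoate | CC(C)[Si](C(C)C)(C(C)C)OC(=O)[C@@H](OC(=O)/C=C/C=C/C(=O)OC(C)(C)C)CCC#C | intermediate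
12 | (E)-alkenyl(dicyclohexyl)borane from 11, boron on C6 | CC(C)[Si](C(C)C)(C(C)C)OC(=O)[C@@H](OC(=O)/C=C/C=C/C(=O)OC(C)(C)C)CC/C=C/B(C1CCCCC1)C1CCCCC1 | intermediate
13 | (E)-alkenyl(methyl)zinc from 12, zinc on C6 | CC(C)[Si](C(C)C)(C(C)C)OC(=O)[C@@H](OC(=O)/C=C/C=C/C(=O)OC(C)(C)C)CC/C=C/[Zn]C | intermediate
14 | triisopropylsilyl (2S,5E,7R)-2-{[(2E,4E)-6-tert-butoxy-6-oxohexa-2,4-dienoyl]oxy}-7-hydroxy-7-[(2S,3S)-3-propyloxiran-2-yl]hept-5-enoate | CC(C)[Si](C(C)C)(C(C)C)OC(=O)[C@@H](OC(=O)/C=C/C=C/C(=O)OC(C)(C)C)CC/C=C/[C@@H](O)[C@@H]1O[C@H]1CCC | intermediate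
15 | (2S,5E,7R)-2-{[(2E,4E)-6-tert-butoxy-6-oxohexa-2,4-dienoyl]oxy}-7-hydroxy-7-[(2S,3S)-3-propyloxiran-2-yl]hept-5-enoic acid (seco epoxy acid) | OC(=O)[C@@H](OC(=O)/C=C/C=C/C(=O)OC(C)(C)C)CC/C=C/[C@@H](O)[C@@H]1O[C@H]1CCC | intermediate
16 | titanium chelate of 15: di(isopropoxy)titanium bound to the C7 alkoxide and the C1 carboxylate, drawn as the monomer | CC(C)O[Ti]2(OC(C)C)OC(=O)[C@@H](OC(=O)/C=C/C=C/C(=O)OC(C)(C)C)CC/C=C/[C@@H](O2)[C@@H]1O[C@H]1CCC | intermediate
17 | tert-butyl (2E,4E)-6-{[(3S,6E,8R,9S,10R)-8,9-dihydroxy-2-oxo-10-propyl-3,4,5,8,9,10-hexahydro-2H-oxecin-3-yl]oxy}-6-oxohexa-2,4-dienoate | CCC[C@H]1OC(=O)[C@@H](OC(=O)/C=C/C=C/C(=O)OC(C)(C)C)CC/C=C/[C@@H](O)[C@@H]1O | intermediate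
18 | (2E,4E)-6-{[(3S,6E,8R,9S,10R)-8,9-dihydroxy-2-oxo-10-propyl-3,4,5,8,9,10-hexahydro-2H-oxecin-3-yl]oxy}-6-oxohexa-2,4-dienoic acid | CCC[C@H]1OC(=O)[C@@H](OC(=O)/C=C/C=C/C(=O)O)CC/C=C/[C@@H](O)[C@@H]1O | target

**Step count**

Total steps: 10. Longest linear sequence: 7 steps (steps 3, 4, 6, 7, 8, 9, 10, from 4).

**Steps most likely to fail**

Step 9. The tethered carboxylate may fail to reach C9, so that intermolecular opening (oligomers), opening by isopropoxide or attack at C8 takes over. The fallback makes the same O–C9 bond by the known intermolecular reaction and closes the ring at the acyl carbon instead. It sets out from 14 and runs as follows: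
- Ti(OiPr)4-mediated opening of the epoxide at C9 by chloroacetic acid, with inversion, should give triisopropylsilyl (2S,5E,7R,8S,9R)-2-{[(2E,4E)-6-tert-butoxy-6-oxohexa-2,4-dienoyl]oxy}-9-[(chloroacetyl)oxy]-7,8-dihydroxydodec-5-enoate F1.
- 2,2-Dimethoxypropane with pyridinium p-toluenesulfonate should give the 7,8-O-isopropylidene acetal of F1, F2.
- Thiourea with NaHCO3 in THF–i-PrOH should remove the chloroacetyl group to give the C9 alcohol of the acetonide, F3.
- Bu4NF/AcOH should cleave the silyl ester to give the 9-hydroxy acid acetonide F4.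
- Shiina macrolactonization (2-methyl-6-nitrobenzoic anhydride, DMAP, high dilution) should close the ten-membered ring with retention at C9 to give the 7,8-O-isopropylidene derivative of 17, F5.
- Aqueous CF3CO2H should remove the acetonide and the tert-butyl ester together, and the fallback comes back to the route at 18.

Step 7. Facial selectivity may be poor if the Felkin–Anh bias or coordination of the epoxide oxygen to zinc overrides the ligand, and the borane may reduce other groups. The fallback sets out from 11 and 3. The same sequence run with the (−)-MIB antipode, where ligand and substrate bias reinforce each other, should give the C7 epimer of 14, the (7S)-alcohol F6. Mitsunobu inversion with chloroacetic acid (PPh3, diisopropyl azodicarboxylate, toluene, 0 °C) should give the (7R)-chloroacetate of 14, F7. Thiourea with NaHCO3 in THF–i-PrOH should remove the chloroacetyl group, and the fallback comes back to the route at 14.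

Step 6. The silyl group may migrate from the carboxylate to the C2 hydroxyl, or the silyl ester may be lost, in competition with acylation; the same weakness would show again in step 7. The fallback replaces the silyl ester by a carbon-based ester that fluoride removes by fragmentation. It sets out from 7. 2-(Trimethylsilyl)ethyl 2,2,2-trichloroacetimidate in hot toluene should esterify the acid alone to give 2-(trimethylsilyl)ethyl (2S)-2-hydroxyhex-5-ynoate F8. Steglich acylation with 10 should give the 2-(trimethylsilyl)ethyl analogue of 11, F9. The hydroboration, zinc exchange and ligand-controlled addition to 3 described in step 7 should give the 2-(trimethylsilyl)ethyl analogue of 14, F10. Tris(dimethylamino)sulfonium difluorotrimethylsilicate in DMF should cleave the ester, and the fallback comes back to the route at 15.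

**Further compounds**

F1 | step 9 | triisopropylsilyl (2S,5E,7R,8S,9R)-2-{[(2E,4E)-6-tert-butoxy-6-oxohexa-2,4-dienoyl]oxy}-9-[(chloroacetyl)oxy]-7,8-dihydroxydodec-5-enoate | CC(C)[Si](C(C)C)(C(C)C)OC(=O)[C@@H](OC(=O)/C=C/C=C/C(=O)OC(C)(C)C)CC/C=C/[C@@H](O)[C@H](O)[C@@H](CCC)OC(=O)CCl
F2 | step 9 | 7,8-O-isopropylidene acetal of F1 | CC(C)[Si](C(C)C)(C(C)C)OC(=O)[C@@H](OC(=O)/C=C/C=C/C(=O)OC(C)(C)C)CC/C=C/[C@H]1OC(C)(C)O[C@@H]1[C@@H](CCC)OC(=O)CCl
F3 | step 9 | C9 alcohol from F2 (chloroacetyl removed) | CC(C)[Si](C(C)C)(C(C)C)OC(=O)[C@@H](OC(=O)/C=C/C=C/C(=O)OC(C)(C)C)CC/C=C/[C@H]1OC(C)(C)O[C@@H]1[C@@H](CCC)O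
F4 | step 9 | 9-hydroxy acid acetonide from F3 (silyl ester removed) | OC(=O)[C@@H](OC(=O)/C=C/C=C/C(=O)OC(C)(C)C)CC/C=C/[C@H]1OC(C)(C)O[C@@H]1[C@@H](CCC)O
F5 | step 9 | 7,8-O-isopropylidene derivative of 17 | CCC[C@H]1OC(=O)[C@@H](OC(=O)/C=C/C=C/C(=O)OC(C)(C)C)CC/C=C/[C@H]2OC(C)(C)O[C@H]12
F6 | step 7 | C7 epimer of 14, the (7S)-alcohol | CC(C)[Si](C(C)C)(C(C)C)OC(=O)[C@@H](OC(=O)/C=C/C=C/C(=O)OC(C)(C)C)CC/C=C/[C@H](O)[C@@H]1O[C@H]1CCC
F7 | step 7 | (7R)-chloroacetate of 14 | CC(C)[Si](C(C)C)(C(C)C)OC(=O)[C@@H](OC(=O)/C=C/C=C/C(=O)OC(C)(C)C)CC/C=C/[C@@H](OC(=O)CCl)[C@@H]1O[C@H]1CCC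
F8 | step 6 | 2-(trimethylsilyl)ethyl (2S)-2-hydroxyhex-5-ynoate | C[Si](C)(C)CCOC(=O)[C@@H](O)CCC#C
F9 | step 6 | 2-(trimethylsilyl)ethyl analogue of 11 | C[Si](C)(C)CCOC(=O)[C@@H](OC(=O)/C=C/C=C/C(=O)OC(C)(C)C)CCC#C
F10 | step 6 | 2-(trimethylsilyl)ethyl analogue of 14 | C[Si](C)(C)CCOC(=O)[C@@H](OC(=O)/C=C/C=C/C(=O)OC(C)(C)C)CC/C=C/[C@@H](O)[C@@H]1O[C@H]1CCC
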